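The numbers in the tables stem from a simulated flask with made-up constants, noise included.

A closed, stirred, isothermal vessel of constant volume takes electrophile, nucleophile and free base, and the candidate must say what it holds after 1.0 h.

| flask | electrophile | nucleophile | free base | remark | time |
|---|---|---|---|---|---|
| gamma | 0.37 M | 0.407 M | 0.37 M | run made earlier |  |
| eta | 0.37 M | 0.407 M | 0.83 M | run made earlier |  |
| epsilon | 0.18 M | 0.407 M | 0.555 M | run made earlier |  |
| flask | 0.37 M | 0.407 M | 0.555 M |  | 1.0 h |

| run | time / min | electrophile / % | target / % |
|---|---|---|---|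
| gamma | 6.00 | 17.0 | 83.3 |
| gamma | 12.0 | 9.9 | 90.5 |
| gamma | 20.0 | 7.1 | 93.4 |
| gamma | 25.0 | 6.6 | 93.5 |
| gamma | 30.0 | 5.0 | 94.8 |
| gamma | 40.0 | 5.1 | 93.6 |
| eta | 6.00 | 13.1 | 86.7 |
| eta | 12.0 | 8.0 | 91.0 |
| eta | 20.0 | 7.0 | 92.8 |
| eta | 25.0 | 7.4 | 92.5 |
| eta | 30.0 | 7.8 | 93.1 |
| eta | 40.0 | 7.6 | 92.6 |
| epsilon | 8.00 | 1.6 | 99.1 |
| epsilon | 15.0 | 0 | 99.9 |
| epsilon | 20.0 | 0 | 100.4 |
| epsilon | 30.0 | 0.4 | 101.1 |
| epsilon | 40.0 | 0.7 | 100.0 |

(scatter of a reading: 0.5 percentage points)

- the earlier runs do not show how much of nucleophile is bound; that part of a forecast is a guess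

- part of the electrophile that has reacted at 1.0 h
- share of the unused nucleophile that is free and not bound as protonated nucleophile, at 1.0 h

Where does the electrophile stop? Near gamma and eta, whose last readings show 5.1 % and 7.6 % left. The flask's base charge lies above gamma's and below eta's, so I take their mean and commit to 93.6 % reacted.

Is the stall caused by nucleophile bound as protonated nucleophile? I assume one acid set free per electrophile reacted. More base should then lift the plateau, yet eta, with more base than gamma, reads 92.4 % reacted, less than gamma's 94.9 %. So I read the stall as nucleophile lost by a route that makes no target, with nucleophile as the limiting reagent despite 1.10 equivalents charged.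

What measures the protection against binding? The flask's base margin is 0.564: the base charged, as a fraction of the electrophile charged, minus the fraction of electrophile reacted.

And the weak spot? Gamma's margin is just 0.0510 and eta's 1.32, yet both are positive and both stall. The flask's margin is positive too, so I guess the free share stands high, though the runs do not show it.

The forecast says 93.7 % reacted (92 % to 95.3 %) and, differing from me, 35 % free (10 % to 80 %), since “much of the leftover nucleophile is bound, perhaps most of it”.

The flask gives 93.6 % reacted and 98.5 % free, and at 1.00 h it still holds 38 % of its free base.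

acid set free + free base ⇌ salt of the base (K = 9900 M⁻¹, k = 16.0 M⁻¹ min⁻¹); 2 nucleophile → self-condensation product (k = 0.810 M⁻¹ min⁻¹); nucleophile + acid set free ⇌ protonated nucleophile, settled at all times (K = 90.0 M⁻¹); electrophile + nucleophile → acid set free + target (k = 5.50 M⁻¹ min⁻¹) With the reacted fraction found, the flask's margin stands at 0.564. The neighbour flask with 0.33 M of free base, 0.892 equiv against the electrophile, reacts to 94.7 %, so its margin is −0.0553, below zero, and there the free share of the unused nucleophile at 1.00 h is 34.5 %.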